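## Retrosynthetic overview

1. Target 12 ⇒ open-chain pentaketide equivalent 9, a triketo-dioxinone that already carries the farnesylated quaternary carbon. C8a–C4a aldol condensation closes the carbocycle first; C3-enol O→C1 lactonisation (loss of acetone) then closes the α-pyrone. This is the polyketide order (aldol, then lactonisation), run on a chain that cannot aromatise.
2. 9 ⇒ C6–C7 Claisen-type disconnection: enol lactone 4 (farnesylated triketide pyrone) plus the γ-dienolate of dioxinone 7 (diketide unit carrying the C7 methyl).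
3. 4 ⇒ catalytic asymmetric C-farnesylation of triketide pyrone 3 with farnesyl carbonate 2; this sets the only stereocentre.
4. 7 ⇐ 5 by γ-methylation; 2 ⇐ farnesol 1.

Assumptions (one line): "farnesyl" = (2E,6E)-3,7,11-trimethyldodeca-2,6,10-trien-1-yl; the target stereocentre C5 is S; pyrone 3 is bought as a catalogue compound; the ligand enantiomer (both are commercial) is chosen to give (S)-4.

## Route

Step 1
Reactants: 1 (2E,6E)-farnesol
Product: 2 tert-butyl (2E,6E)-farnesyl carbonate
Conditions: Boc2O (1.3 equiv), n-Bu4NHSO4 (5 mol%), 30% aq. NaOH, CH2Cl2, 0 °C → rt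
Reagents that add atoms: di-tert-butyl dicarbonate, CC(C)(C)OC(=O)OC(=O)OC(C)(C)C
Why: Phase-transfer O-tert-butoxycarbonylation of a primary allylic alcohol is routine and leaves the trisubstituted alkenes untouched; no stereocentre is formed, and the tert-butyl carbonate later releases only CO2 and non-nucleophilic tert-butanol.

Step 2
Reactants: 2 tert-butyl (2E,6E)-farnesyl carbonate; 3 4-hydroxy-3,6-dimethyl-2H-pyran-2-one
Product: 4 (3S)-3-farnesyl-3,6-dimethyl-2H-pyran-2,4(3H)-dione
Conditions: 2 (1.1 equiv), [Pd2(dba)3]·CHCl3 (2.5 mol%), ANDEN-phenyl Trost ligand (7.5 mol%, whichever enantiomer delivers (S)-4), degassed toluene, 0 °C → rt, no added base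
Reagents that add atoms: none
Why: Proposed new method: Tsuji–Trost asymmetric allylic alkylation in which decarboxylative ionisation of 2 supplies the base for the acidic pyrone (pKa about 5), the soft C3 nucleophile attacks the unsubstituted terminus of the Pd–allyl electrophile (linear, E-retained product), any O-allyl product re-ionises under Pd(0) and funnels to the C-allyl dione, and the chiral pocket of the ligand selects one enantiotopic face of C3 to set the quaternary S centre; the closest known reactions are Pd-catalysed C3-allylation of 4-hydroxy-2-pyrones to 3,3-disubstituted pyrandiones and Trost-ligand asymmetric prenylation/geranylation of cyclic β-keto esters and 3-substituted oxindoles.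

Step 3
Reactants: 5 2,2,6-trimethyl-4H-1,3-dioxin-4-one
Product: 7 6-ethyl-2,2-dimethyl-4H-1,3-dioxin-4-one, via lithium methylidene-dioxinolate 6 (not isolated)
Conditions: LDA (1.1 equiv, commercial solution), THF, −78 °C; then MeI (1.5 equiv), DMPU, −78 → −30 °C
Reagents that add atoms: iodomethane, CI
Why: Vinylogous (γ) enolate alkylation: the cross-conjugated lithium dienolate of the dioxinone behaves like an acetoacetate dianion and is methylated at the exocyclic carbon; no stereocentre is formed.

Step 4
Reactants: 7 6-ethyl-2,2-dimethyl-4H-1,3-dioxin-4-one; 4 (3S)-3-farnesyl-3,6-dimethyl-2H-pyran-2,4(3H)-dione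
Product: 9 6-[(4S)-4-farnesyl-4-methyl-3,5,7-trioxooctan-2-yl]-2,2-dimethyl-4H-1,3-dioxin-4-one (epimers at the new CH(Me); keto/enol mixture), via lithium ethylidene-dioxinolate 8 (not isolated)
Conditions: 7 (2.2 equiv), LDA (2.2 equiv), THF, −78 °C, 1 h; add 4 (1.0 equiv), −78 → −40 °C; AcOH quench at −78 °C
Reagents that add atoms: none
Why: Proposed new method: Claisen-type C-acylation of the dioxinone γ-dienolate by the enol-lactone carbonyl of 4 (a vinylogous anhydride), with ring opening that releases a stabilised β-diketone enolate and is therefore irreversible, whereas 1,2-addition at the C4 ketone is reversible; the second equivalent of dienolate deprotonates the new tricarbonyl CH and prevents over-addition; the quaternary centre is not touched and the new CH(Me) centre is inconsequential (it becomes sp2); the closest known reactions are γ-acylation of dioxinone dienolates with acyl chlorides or imidazolides and the Fujimoto–Belleau opening of enol lactones by carbon nucleophiles.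

Step 5
Reactants: 9 6-[(4S)-4-farnesyl-4-methyl-3,5,7-trioxooctan-2-yl]-2,2-dimethyl-4H-1,3-dioxin-4-one
Product: 12 5-farnesyl-isochromene [(5S)-5-farnesyl-8-hydroxy-3,5,7-trimethyl-1H-isochromene-1,6(5H)-dione], via aldol adduct 10 (not isolated), via dienone acetonide 11 (not isolated)
Conditions: Et3N (3 equiv), CH2Cl2, rt; then DBU (2 equiv), 40 °C; pH 5 buffer wash (no strong acid, T ≤ 40 °C)
Reagents that add atoms: none
Why: Proposed new method: biomimetic polyketide cascade in which the dioxinone α-carbon (C8a) adds to the C4a ketone (intramolecular aldol; the dioxinone masks C8 so the alternative C4→C8 folding is blocked), E1cB dehydration gives the cross-conjugated dienone acetonide, which cannot aromatise because C5 is quaternary, and the C3 enolate then attacks the acylal carbonyl C1 and expels acetone to close the α-pyrone; the S centre is a non-enolisable quaternary carbon and is carried through unchanged; the closest known reactions are the base-mediated aldol aromatisation of diketo-dioxinones to resorcylate acetonides and the enol-lactonisation of 2-(2-oxopropyl)benzoates to 3-methylisocoumarins, and base-only conditions avoid cationic cyclisation of the polyene and [3,3] shifts of the farnesyl group.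

## Compound list

1 | (2E,6E)-farnesol | CC(C)=CCC/C(C)=C/CC/C(C)=C/CO | starting material
2 | tert-butyl (2E,6E)-farnesyl carbonate | CC(C)=CCC/C(C)=C/CC/C(C)=C/COC(=O)OC(C)(C)C | intermediate
3 | 4-hydroxy-3,6-dimethyl-2H-pyran-2-one | CC1=CC(O)=C(C)C(=O)O1 | starting material
4 | (3S)-3-farnesyl-3,6-dimethyl-2H-pyran-2,4(3H)-dione | CC(C)=CCC/C(C)=C/CC/C(C)=C/C[C@]1(C)C(=O)OC(C)=CC1=O | intermediate
5 | 2,2,6-trimethyl-4H-1,3-dioxin-4-one | CC1=CC(=O)OC(C)(C)O1 | starting material
6 | lithium 2,2-dimethyl-6-methylidene-6H-1,3-dioxin-4-olate | C=C1C=C([O-])OC(C)(C)O1.[Li+] | intermediate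
7 | 6-ethyl-2,2-dimethyl-4H-1,3-dioxin-4-one | CCC1=CC(=O)OC(C)(C)O1 | intermediate
8 | lithium 6-ethylidene-2,2-dimethyl-6H-1,3-dioxin-4-olate | CC=C1C=C([O-])OC(C)(C)O1.[Li+] | intermediate
9 | 6-[(4S)-4-farnesyl-4-methyl-3,5,7-trioxooctan-2-yl]-2,2-dimethyl-4H-1,3-dioxin-4-one | CC(C)=CCC/C(C)=C/CC/C(C)=C/C[C@@](C)(C(=O)CC(C)=O)C(=O)C(C)C1=CC(=O)OC(C)(C)O1 | intermediate
10 | (6S)-6-farnesyl-5-hydroxy-2,2,6,8-tetramethyl-5-(2-oxopropyl)-5,8-dihydro-4H-1,3-benzodioxine-4,7(6H)-dione | CC(C)=CCC/C(C)=C/CC/C(C)=C/C[C@]1(C)C(=O)C(C)C2=C(C(=O)OC(C)(C)O2)C1(O)CC(C)=O | intermediate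
11 | (6S)-6-farnesyl-2,2,6,8-tetramethyl-5-(2-oxopropyl)-4H-1,3-benzodioxine-4,7(6H)-dione | CC(C)=CCC/C(C)=C/CC/C(C)=C/C[C@]1(C)C(=O)C(C)=C2OC(C)(C)OC(=O)C2=C1CC(C)=O | intermediate
12 | 5-farnesyl-isochromene, (5S)-5-farnesyl-8-hydroxy-3,5,7-trimethyl-1H-isochromene-1,6(5H)-dione | CC(C)=CCC/C(C)=C/CC/C(C)=C/C[C@]1(C)C(=O)C(C)=C(O)c2c1cc(C)oc2=O | target

## Step count and risks

Total steps: 5. Longest linear sequence: 4 (1 → 2 → 4 → 9 → 12).

Three steps most likely to fail:

**Step 5 (cascade).** The risks are a slow aldol at the hindered C4a ketone and a competing aldol of the C7 carbon onto the C3 methyl ketone. Fallback, setting out from 4 and coming back at 12: reverse the order of bond formation so that the methyl ketone is never free while the carbocycle forms. Knoevenagel condensation of 4 at its C4 ketone with commercial methyl 3-oxopentanoate (TiCl4, pyridine, THF, 0 °C → rt) gives the alkylidene keto ester methyl 2-[(3S)-3-farnesyl-3,6-dimethyl-2-oxo-2,3-dihydro-4H-pyran-4-ylidene]-3-oxopentanoate F3. DBU (THF, rt) then deprotonates the propionyl CH2, which acylates intramolecularly on the enol-lactone carbonyl; this closes the carbocycle and releases the C3 enolate, which lactonises onto the methyl ester to give 12.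

**Step 4 (acyl substitution on the enol lactone).** The risks are deprotonation of the 6-methyl of 4, or attack at C4/C6 by the hindered secondary dienolate 8. Fallback, setting out from 4 and dienolate 6 (made from 5 as in step 3) and coming back at 9: use the unhindered primary dienolate 6 (2.2 equiv, THF, −78 °C) to open 4, giving the des-methyl triketo-dioxinone 6-[(3R)-3-farnesyl-3-methyl-2,4,6-trioxoheptyl]-2,2-dimethyl-4H-1,3-dioxin-4-one F2. It has the same spatial arrangement as 4; the descriptor changes only through CIP priorities. The C7 methyl is then introduced through the dianion (LiHMDS 2.1 equiv, then MeI 1.0 equiv, THF/DMPU, −78 °C), which alkylates at the more basic carbanion between the ketone and the dioxinone, giving 9.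

**Step 2 (asymmetric farnesylation).** The risks are low ee with a linear trisubstituted allyl unit and partial E/Z scrambling at the 2,3-alkene. Fallback, setting out from 2 and 3 and coming back at 4: run the allylation with achiral Pd(PPh3)4 (toluene, rt) to give racemic 3-farnesyl-3,6-dimethyl-2H-pyran-2,4(3H)-dione F1. Resolve it by preparative chiral SFC; the (S)-enantiomer is 4, and the (R)-enantiomer of the pyrandione F4 is discarded.

## Further compounds

F1 | step 2 | racemic 3-farnesyl-3,6-dimethyl-2H-pyran-2,4(3H)-dione | CC(C)=CCC/C(C)=C/CC/C(C)=C/CC1(C)C(=O)OC(C)=CC1=O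
F4 | step 2 | (3R)-3-farnesyl-3,6-dimethyl-2H-pyran-2,4(3H)-dione | CC(C)=CCC/C(C)=C/CC/C(C)=C/C[C@@]1(C)C(=O)OC(C)=CC1=O
F2 | step 4 | 6-[(3R)-3-farnesyl-3-methyl-2,4,6-trioxoheptyl]-2,2-dimethyl-4H-1,3-dioxin-4-one | CC(C)=CCC/C(C)=C/CC/C(C)=C/C[C@@](C)(C(=O)CC(C)=O)C(=O)CC1=CC(=O)OC(C)(C)O1
F3 | step 5 | methyl 2-[(3S)-3-farnesyl-3,6-dimethyl-2-oxo-2,3-dihydro-4H-pyran-4-ylidene]-3-oxopentanoate | CC(C)=CCC/C(C)=C/CC/C(C)=C/C[C@]1(C)C(=O)OC(C)=CC1=C(C(=O)OC)C(=O)CC
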